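## Retrosynthetic overview

1. The (3E,5E)-diene is cut at its central C(sp2)–C(sp2) bond into an irone-type terminal alkyne and a bicyclic (E)-alkenyl iodide (hydrozirconation/Negishi); the aldehyde and the primary alcohol are unmasked last.
2. The oxolane ring comes from a γ-lactone (DIBAL, then Et3SiH/BF3) and the C2 carbinol from a ketone plus a methyl nucleophile (bicycle numbered as 6-oxabicyclo[3.2.1]octane: C1 quaternary, C2 carbinol, C5 ether carbon, O6, C7, C8 bridge).
3. Key step: the bicyclic keto-lactone is made from an acyclic α-alkyl β-keto ester by Mn(III) oxidative radical cyclisation (C1–C8 bond, 6-endo) ending in cationic lactonisation (C5–O6). The carbocycle and the lactone ring close in one operation, and C1, C5 and C8 are set from one Roche-ester centre and one alkene geometry.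
4. The keto ester comes from alkylation, Claisen condensation and Johnson–Claisen rearrangement (alkene geometry) of an allylic alcohol built from a Roche-ester alkyne and a C4 aldehyde.
5. The irone ring is built separately: Robinson annulation, dehydrogenation, Cu-catalysed asymmetric methyl addition, then anti-SN2′ alkynylation of an allylic phosphate.

Assumption: ethynyl(triisopropyl)silane and 4-[(tert-butyldiphenylsilyl)oxy]butanal are purchased as the silyl-protected forms of ethyne and 4-hydroxybutanal.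

## Route

**Irone alkyne (steps 1–6)**

Step 1
Reactants: 1 2-methylpropanal; 2 pent-1-en-3-one
Product: 4 2,4,4-trimethylcyclohex-2-en-1-one, via 2,2-dimethyl-5-oxoheptanal 3 (not isolated)
Conditions: H2SO4 (cat.), toluene, 50 °C then reflux (Dean–Stark)
Reagents that add atoms: none
Why: Robinson annulation (acid-catalysed Michael addition of the aldehyde enol to the enone, then aldol condensation of the ethyl ketone CH2 onto the neopentyl aldehyde) is the standard entry to 4,4-dialkylcyclohexenones and creates no stereocentre.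

Step 2
Reactants: 4 2,4,4-trimethylcyclohex-2-en-1-one
Product: 5 2,4,4-trimethylcyclohexa-2,5-dien-1-one
Conditions: DDQ (1.3 equiv), TsOH (cat.), 1,4-dioxane, reflux
Reagents that add atoms: none
Why: DDQ dehydrogenation of an enone to the cross-conjugated dienone (as in Δ4-3-keto steroid to Δ1,4-dienone) can only remove the C5/C6 hydrogens because C4 is quaternary.

Step 3
Reactants: 5 2,4,4-trimethylcyclohexa-2,5-dien-1-one
Product: 6 (5S)-2,4,4,5-tetramethylcyclohex-2-en-1-one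
Conditions: Me3Al (1.4 equiv), CuTC (2 mol %), chiral phosphoramidite (4 mol %, enantiomer that gives 5S), Et2O, −30 °C; aq. NH4Cl
Reagents that add atoms: trimethylaluminium, C[Al](C)C
Why: Cu-catalysed asymmetric conjugate addition to a 4,4-disubstituted cyclohexadienone delivers methyl to the unsubstituted enone arm (the 2-methyl arm is far less reactive), and the ligand sets C5.

Step 4
Reactants: 6 (5S)-2,4,4,5-tetramethylcyclohex-2-en-1-one
Product: 7 (1R,5S)-2,4,4,5-tetramethylcyclohex-2-en-1-ol (OH cis to 5-Me)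
Conditions: NaBH4, CeCl3·7H2O, MeOH, −40 °C
Reagents that add atoms: none
Why: Luche 1,2-reduction with axial hydride delivery gives the pseudo-equatorial alcohol cis to the 5-methyl group, as in carvone to cis-carveol.

Step 5
Reactants: 7 (1R,5S)-2,4,4,5-tetramethylcyclohex-2-en-1-ol
Product: 8 diethyl (1S,5S)-2,4,4,5-tetramethylcyclohex-2-en-1-yl phosphate (O trans to 5-Me)
Conditions: (EtO)2P(O)OH, PPh3, DIAD, THF, 0 °C → rt
Reagents that add atoms: diethyl hydrogen phosphate, CCOP(=O)(O)OCC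
Why: Mitsunobu phosphorylation proceeds by SN2 inversion at C1 and gives the trans-allylic phosphate needed for the anti-SN2′ step.

Step 6
Reactants: 8 diethyl (1S,5S)-2,4,4,5-tetramethylcyclohex-2-en-1-yl phosphate; 9 ethynyl(triisopropyl)silane
Product: 11 (4S,6R)-6-ethynyl-1,4,5,5-tetramethylcyclohex-1-ene, via TIPS-enyne 10 (not isolated)
Conditions: CuCl (10 mol %), 1,10-phenanthroline (12 mol %), LiOt-Bu (1.5 equiv), THF, 40 °C; then TBAF, rt
Reagents that add atoms: none
Why: Cu-catalysed γ-selective allyl–alkynyl coupling (anti-SN2′ of the copper acetylide) puts the alkyne on the γ-carbon anti to the phosphate, i.e. cis to the 5-methyl, and shifts the double bond into the α-irone position; fluoride then cleaves the C–Si bond.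

**Alkylating agent (steps 7–8)**

Step 7
Reactants: 12 pent-3-yn-1-ol
Product: 14 (3E)-4-iodopent-3-en-1-ol, via pentenylzirconocene 13 (not isolated)
Conditions: Cp2Zr(H)Cl (2.5 equiv), THF, rt → 40 °C; then I2, 0 °C
Reagents that add atoms: iodine, II
Why: Hydrozirconation (syn addition, equilibration with excess Schwartz reagent puts Zr on the methyl-bearing carbon) followed by iodinolysis with retention gives the E-alkenyl iodide.

Step 8
Reactants: 14 (3E)-4-iodopent-3-en-1-ol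
Product: 15 (2E)-2,5-diiodopent-2-ene
Conditions: I2, PPh3, imidazole, CH2Cl2, 0 °C
Reagents that add atoms: iodine, II
Why: Appel-type iodination (SN2 on the alkoxyphosphonium ion) converts only the primary alcohol, the alkenyl iodide being inert.

**Core and endgame (steps 9–21)**

Step 9
Reactants: 16 methyl (2R)-3-hydroxy-2-methylpropanoate
Product: 17 methyl (2R)-3-[(tert-butyldimethylsilyl)oxy]-2-methylpropanoate
Conditions: TBSCl, imidazole, DMF, rt
Reagents that add atoms: tert-butyldimethylsilyl chloride, CC(C)(C)[Si](C)(C)Cl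
Why: Standard silylation protects the primary alcohol that becomes the aldehyde at the end and gives the bulky CH2OTBS group used for facial control in step 15.

Step 10
Reactants: 17 methyl (2R)-3-[(tert-butyldimethylsilyl)oxy]-2-methylpropanoate
Product: 19 tert-butyldimethyl{[(2S)-2-methylbut-3-yn-1-yl]oxy}silane, via aldehyde 18 (not isolated)
Conditions: DIBAL-H (1.05 equiv), CH2Cl2, −78 °C; then MeOH, K2CO3, dimethyl (1-diazo-2-oxopropyl)phosphonate, −78 °C → rt
Reagents that add atoms: Ohira–Bestmann reagent, COP(=O)(OC)C(=[N+]=[N-])C(C)=O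
Why: One-pot DIBAL half-reduction and Seyferth–Gilbert (Ohira–Bestmann) homologation gives the terminal alkyne without isolating the epimerisable aldehyde, so the Roche stereocentre is kept.

Step 11
Reactants: 19 tert-butyldimethyl{[(2S)-2-methylbut-3-yn-1-yl]oxy}silane; 20 4-[(tert-butyldiphenylsilyl)oxy]butanal
Product: 22 (6S)-7-[(tert-butyldimethylsilyl)oxy]-1-[(tert-butyldiphenylsilyl)oxy]-6-methyl-5-methylideneheptan-4-ol (both C4 epimers), via vinylalane 21 (not isolated)
Conditions: 19 (1.3 equiv), Ni(dppp)Cl2 (3 mol %), DIBAL-H (1.25 equiv), THF, 0 °C → rt; MeLi (1.25 equiv), −78 °C; then 20, −78 → 0 °C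
Reagents that add atoms: none
Why: Ni-catalysed α-selective (Markovnikov) hydroalumination gives the 2-alumino-1-alkene, whose methyl ate complex transfers the alkenyl group to the aldehyde (1,2-addition); the new carbinol centre forms as both epimers and is erased in step 12.

Step 12
Reactants: 22 (6S)-7-[(tert-butyldimethylsilyl)oxy]-1-[(tert-butyldiphenylsilyl)oxy]-6-methyl-5-methylideneheptan-4-ol; 23 1,1,1-trimethoxyethane
Product: 24 methyl (4Z)-4-{(2S)-1-[(tert-butyldimethylsilyl)oxy]propan-2-yl}-8-[(tert-butyldiphenylsilyl)oxy]oct-4-enoate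
Conditions: EtCO2H (cat.), xylene, 130 °C (MeOH distilled off)
Reagents that add atoms: none
Why: Johnson–Claisen [3,3] rearrangement through a chair with the silyloxypropyl chain equatorial gives the trisubstituted alkene with the new CH2CH2CO2Me chain trans to that chain (4Z by CIP), whichever carbinol epimer reacts.

Step 13
Reactants: 24 methyl (4Z)-4-{(2S)-1-[(tert-butyldimethylsilyl)oxy]propan-2-yl}-8-[(tert-butyldiphenylsilyl)oxy]oct-4-enoate; 25 tert-butyl acetate
Product: 26 tert-butyl (6Z)-6-{(2S)-1-[(tert-butyldimethylsilyl)oxy]propan-2-yl}-10-[(tert-butyldiphenylsilyl)oxy]-3-oxodec-6-enoate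
Conditions: LDA (3.2 equiv), 25 (3.2 equiv), THF, −78 °C; then 24, −78 → −20 °C; aq. NH4Cl
Reagents that add atoms: none
Why: Crossed Claisen condensation, in which the excess ester enolate deprotonates the β-keto ester as it forms and so prevents a second addition.

Step 14
Reactants: 26 tert-butyl (6Z)-6-{(2S)-1-[(tert-butyldimethylsilyl)oxy]propan-2-yl}-10-[(tert-butyldiphenylsilyl)oxy]-3-oxodec-6-enoate; 15 (2E)-2,5-diiodopent-2-ene
Product: 27 tert-butyl (6Z)-6-{(2S)-1-[(tert-butyldimethylsilyl)oxy]propan-2-yl}-10-[(tert-butyldiphenylsilyl)oxy]-2-[(3E)-4-iodopent-3-en-1-yl]-3-oxodec-6-enoate (C2 epimers)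
Conditions: NaH, THF/DMF, 0 °C; then 15, rt → 45 °C
Reagents that add atoms: none
Why: SN2 C-alkylation of the β-keto ester enolate takes place only at the primary sp3 iodide (the alkenyl iodide cannot be displaced) and puts the side-chain handle on the carbon that becomes the quaternary bridgehead.

Step 15 (key step)
Reactants: 27 tert-butyl (6Z)-6-{(2S)-1-[(tert-butyldimethylsilyl)oxy]propan-2-yl}-10-[(tert-butyldiphenylsilyl)oxy]-2-[(3E)-4-iodopent-3-en-1-yl]-3-oxodec-6-enoate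
Product: 29 (1R,5R,8S)-5-{(2R)-1-[(tert-butyldimethylsilyl)oxy]propan-2-yl}-8-{3-[(tert-butyldiphenylsilyl)oxy]propyl}-1-[(3E)-4-iodopent-3-en-1-yl]-6-oxabicyclo[3.2.1]octane-2,7-dione, via cyclised tertiary radical 28 (not isolated)
Conditions: Mn(OAc)3·2H2O (2.3 equiv), degassed AcOH (0.02 M), 30–40 °C
Reagents that add atoms: none
Why: Mn(III)-based oxidative free-radical cyclisation (Snider type): the Mn(III) enolate gives the α-radical, which closes 6-endo onto the CH end of the trisubstituted alkene through a chair with the ester axial and the silyloxypropyl chain equatorial, on the alkene face anti to CH2OTBS (allylic 1,3-strain holds the allylic H in the alkene plane), and Mn(III) oxidises the tertiary radical to the cation that the axial tert-butyl ester traps with loss of isobutene, so C1, C8 and C5 are set together.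

Step 16
Reactants: 29 (1R,5R,8S)-5-{(2R)-1-[(tert-butyldimethylsilyl)oxy]propan-2-yl}-8-{3-[(tert-butyldiphenylsilyl)oxy]propyl}-1-[(3E)-4-iodopent-3-en-1-yl]-6-oxabicyclo[3.2.1]octane-2,7-dione
Product: 30 (1R,2S,5R,8S)-2-hydroxy-2-methyl-5-{(2R)-1-[(tert-butyldimethylsilyl)oxy]propan-2-yl}-8-{3-[(tert-butyldiphenylsilyl)oxy]propyl}-1-[(3E)-4-iodopent-3-en-1-yl]-6-oxabicyclo[3.2.1]octan-7-one
Conditions: MeMgBr, CeCl3, THF, −78 °C
Reagents that add atoms: methylmagnesium bromide, C[Mg]Br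
Why: Organocerium 1,2-addition to the ketone (faster than attack on the hindered bridged lactone, no enolisation) comes from the face of the one-carbon bridge, anti to the lactone bridge beside the carbonyl, which puts methyl syn to C8–H and the hydroxyl equatorial (2S).

Step 17
Reactants: 30 (1R,2S,5R,8S)-2-hydroxy-2-methyl-5-{(2R)-1-[(tert-butyldimethylsilyl)oxy]propan-2-yl}-8-{3-[(tert-butyldiphenylsilyl)oxy]propyl}-1-[(3E)-4-iodopent-3-en-1-yl]-6-oxabicyclo[3.2.1]octan-7-one
Product: 32 (1S,2S,5R,8S)-2-methyl-5-{(2R)-1-[(tert-butyldimethylsilyl)oxy]propan-2-yl}-8-{3-[(tert-butyldiphenylsilyl)oxy]propyl}-1-[(3E)-4-iodopent-3-en-1-yl]-6-oxabicyclo[3.2.1]octan-2-ol, via lactol 31 (not isolated)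
Conditions: DIBAL-H (3 equiv), CH2Cl2, −78 °C; then Et3SiH, BF3·OEt2, −78 → −40 °C
Reagents that add atoms: none
Why: DIBAL reduction stops at the lactol (aluminium hemiacetal), which BF3 ionises to the bicyclic oxocarbenium ion that Et3SiH reduces (ionic hydrogenation) to the oxolane, without touching a stereocentre.

Step 18
Reactants: 32 (1S,2S,5R,8S)-2-methyl-5-{(2R)-1-[(tert-butyldimethylsilyl)oxy]propan-2-yl}-8-{3-[(tert-butyldiphenylsilyl)oxy]propyl}-1-[(3E)-4-iodopent-3-en-1-yl]-6-oxabicyclo[3.2.1]octan-2-ol; 11 (4S,6R)-6-ethynyl-1,4,5,5-tetramethylcyclohex-1-ene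
Product: 34 (1S,2S,5R,8S)-2-methyl-1-{(3E,5E)-4-methyl-6-[(1R,5S)-2,5,6,6-tetramethylcyclohex-2-en-1-yl]hexa-3,5-dien-1-yl}-5-{(2R)-1-[(tert-butyldimethylsilyl)oxy]propan-2-yl}-8-{3-[(tert-butyldiphenylsilyl)oxy]propyl}-6-oxabicyclo[3.2.1]octan-2-ol, via irone vinylzirconocene 33 (not isolated)
Conditions: 11 (1.6 equiv), Cp2Zr(H)Cl (1.6 equiv), THF, rt; then ZnCl2, 32, Pd(PPh3)4 (5 mol %), THF, rt
Reagents that add atoms: none
Why: syn-Hydrozirconation of the terminal alkyne gives the E-alkenylzirconocene, and Zn-assisted Negishi coupling with the alkenyl iodide proceeds with retention at both partners to give the 3E,5E-diene.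

Step 19
Reactants: 34 (the bis-silyl ether named in step 18)
Product: 35 (2R)-2-[(1S,2S,5R,8S)-2-hydroxy-2-methyl-1-{(3E,5E)-4-methyl-6-[(1R,5S)-2,5,6,6-tetramethylcyclohex-2-en-1-yl]hexa-3,5-dien-1-yl}-8-{3-[(tert-butyldiphenylsilyl)oxy]propyl}-6-oxabicyclo[3.2.1]octan-5-yl]propan-1-ol
Conditions: HF·pyridine, pyridine, THF, 0 °C
Reagents that add atoms: none
Why: Selective desilylation, since the primary TBS ether is cleaved much faster than the TBDPS ether under buffered HF.

Step 20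
Reactants: 35 (the primary alcohol named in step 19)
Product: 36 (2S)-2-[(1S,2S,5R,8S)-2-hydroxy-2-methyl-1-{(3E,5E)-4-methyl-6-[(1R,5S)-2,5,6,6-tetramethylcyclohex-2-en-1-yl]hexa-3,5-dien-1-yl}-8-{3-[(tert-butyldiphenylsilyl)oxy]propyl}-6-oxabicyclo[3.2.1]octan-5-yl]propanal
Conditions: Dess–Martin periodinane, NaHCO3, CH2Cl2, 0 °C → rt
Reagents that add atoms: none
Why: Dess–Martin oxidation of the only primary alcohol under buffered, non-basic conditions gives the aldehyde without epimerising the α-centre or opening the β-alkoxy aldehyde, and the tertiary alcohol is inert.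

Step 21
Reactants: 36 (the aldehyde named in step 20)
Product: 37 (2S)-2-[(1S,2S,5R,8S)-2-hydroxy-8-(3-hydroxypropyl)-2-methyl-1-{(3E,5E)-4-methyl-6-[(1R,5S)-2,5,6,6-tetramethylcyclohex-2-en-1-yl]hexa-3,5-dien-1-yl}-6-oxabicyclo[3.2.1]octan-5-yl]propanal (CNP0419303.1)
Conditions: HF·pyridine, pyridine, THF, rt
Reagents that add atoms: none
Why: Fluoride-mediated cleavage of the TBDPS ether under buffered, weakly acidic conditions frees the primary alcohol while avoiding the base that would epimerise or β-eliminate the aldehyde.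

## Compound list

1 | 2-methylpropanal | CC(C)C=O | starting material
2 | pent-1-en-3-one | CCC(=O)C=C | starting material
3 | 2,2-dimethyl-5-oxoheptanal | CCC(=O)CCC(C)(C)C=O | intermediate
4 | 2,4,4-trimethylcyclohex-2-en-1-one | CC1=CC(C)(C)CCC1=O | intermediate
5 | 2,4,4-trimethylcyclohexa-2,5-dien-1-one | CC1=CC(C)(C)C=CC1=O | intermediate
6 | (5S)-2,4,4,5-tetramethylcyclohex-2-en-1-one | CC1=CC(C)(C)[C@@H](C)CC1=O | intermediate
7 | (1R,5S)-2,4,4,5-tetramethylcyclohex-2-en-1-ol | CC1=CC(C)(C)[C@@H](C)C[C@H]1O | intermediate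
8 | diethyl (1S,5S)-2,4,4,5-tetramethylcyclohex-2-en-1-yl phosphate | CC1=CC(C)(C)[C@@H](C)C[C@@H]1OP(=O)(OCC)OCC | intermediate
9 | ethynyl(triisopropyl)silane | C#C[Si](C(C)C)(C(C)C)C(C)C | starting material
10 | triisopropyl{[(1R,5S)-2,5,6,6-tetramethylcyclohex-2-en-1-yl]ethynyl}silane | CC1=CC[C@H](C)C(C)(C)[C@@H]1C#C[Si](C(C)C)(C(C)C)C(C)C | intermediate
11 | (4S,6R)-6-ethynyl-1,4,5,5-tetramethylcyclohex-1-ene | CC1=CC[C@H](C)C(C)(C)[C@@H]1C#C | intermediate
12 | pent-3-yn-1-ol | CC#CCCO | starting material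
13 | (E)-4-zirconated pent-3-en-1-olate, both Zr as chlorobis(cyclopentadienyl)zirconium | C/C(=C\CCO[Zr](Cl)(C1C=CC=C1)C1C=CC=C1)[Zr](Cl)(C1C=CC=C1)C1C=CC=C1 | intermediate
14 | (3E)-4-iodopent-3-en-1-ol | I/C(C)=C/CCO | intermediate
15 | (2E)-2,5-diiodopent-2-ene | I/C(C)=C/CCI | intermediate
16 | methyl (2R)-3-hydroxy-2-methylpropanoate | COC(=O)[C@H](C)CO | starting material
17 | methyl (2R)-3-[(tert-butyldimethylsilyl)oxy]-2-methylpropanoate | COC(=O)[C@H](C)CO[Si](C)(C)C(C)(C)C | intermediate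
18 | (2R)-3-[(tert-butyldimethylsilyl)oxy]-2-methylpropanal | O=C[C@H](C)CO[Si](C)(C)C(C)(C)C | intermediate
19 | tert-butyldimethyl{[(2S)-2-methylbut-3-yn-1-yl]oxy}silane | C#C[C@H](C)CO[Si](C)(C)C(C)(C)C | intermediate
20 | 4-[(tert-butyldiphenylsilyl)oxy]butanal | O=CCCCO[Si](c1ccccc1)(c1ccccc1)C(C)(C)C | starting material
21 | diisobutyl{(3R)-4-[(tert-butyldimethylsilyl)oxy]-3-methylbut-1-en-2-yl}alumane | C=C([Al](CC(C)C)CC(C)C)[C@H](C)CO[Si](C)(C)C(C)(C)C | intermediate
22 | (6S)-7-[(tert-butyldimethylsilyl)oxy]-1-[(tert-butyldiphenylsilyl)oxy]-6-methyl-5-methylideneheptan-4-ol (C4 epimers) | C=C([C@H](C)CO[Si](C)(C)C(C)(C)C)C(O)CCCO[Si](c1ccccc1)(c1ccccc1)C(C)(C)C | intermediate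
23 | 1,1,1-trimethoxyethane | CC(OC)(OC)OC | starting material
24 | methyl (4Z)-4-{(2S)-1-[(tert-butyldimethylsilyl)oxy]propan-2-yl}-8-[(tert-butyldiphenylsilyl)oxy]oct-4-enoate | COC(=O)CC/C(=C/CCCO[Si](c1ccccc1)(c1ccccc1)C(C)(C)C)[C@H](C)CO[Si](C)(C)C(C)(C)C | intermediate
25 | tert-butyl acetate | CC(=O)OC(C)(C)C | starting material
26 | tert-butyl (6Z)-6-{(2S)-1-[(tert-butyldimethylsilyl)oxy]propan-2-yl}-10-[(tert-butyldiphenylsilyl)oxy]-3-oxodec-6-enoate | CC(C)(C)OC(=O)CC(=O)CC/C(=C/CCCO[Si](c1ccccc1)(c1ccccc1)C(C)(C)C)[C@H](C)CO[Si](C)(C)C(C)(C)C | intermediate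
27 | tert-butyl (6Z)-6-{(2S)-1-[(tert-butyldimethylsilyl)oxy]propan-2-yl}-10-[(tert-butyldiphenylsilyl)oxy]-2-[(3E)-4-iodopent-3-en-1-yl]-3-oxodec-6-enoate (C2 epimers) | CC(C)(C)OC(=O)C(CC/C=C(C)/I)C(=O)CC/C(=C/CCCO[Si](c1ccccc1)(c1ccccc1)C(C)(C)C)[C@H](C)CO[Si](C)(C)C(C)(C)C | intermediate
28 | cyclised tertiary cyclohexyl radical (tert-butyl ester axial on the quaternary carbon, radical on the carbon bearing the silyloxypropan-2-yl group, ring centres as in 29) | I/C(C)=C/CC[C@]1(C(=O)OC(C)(C)C)C(=O)CC[C]([C@H](C)CO[Si](C)(C)C(C)(C)C)[C@H]1CCCO[Si](c2ccccc2)(c2ccccc2)C(C)(C)C | intermediate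
29 | (1R,5R,8S)-5-{(2R)-1-[(tert-butyldimethylsilyl)oxy]propan-2-yl}-8-{3-[(tert-butyldiphenylsilyl)oxy]propyl}-1-[(3E)-4-iodopent-3-en-1-yl]-6-oxabicyclo[3.2.1]octane-2,7-dione | I/C(C)=C/CC[C@]12C(=O)O[C@]([C@H](C)CO[Si](C)(C)C(C)(C)C)(CCC1=O)[C@H]2CCCO[Si](c3ccccc3)(c3ccccc3)C(C)(C)C | intermediate
30 | (1R,2S,5R,8S)-2-hydroxy-2-methyl-5-{(2R)-1-[(tert-butyldimethylsilyl)oxy]propan-2-yl}-8-{3-[(tert-butyldiphenylsilyl)oxy]propyl}-1-[(3E)-4-iodopent-3-en-1-yl]-6-oxabicyclo[3.2.1]octan-7-one | I/C(C)=C/CC[C@]12C(=O)O[C@]([C@H](C)CO[Si](C)(C)C(C)(C)C)(CC[C@]1(C)O)[C@H]2CCCO[Si](c3ccccc3)(c3ccccc3)C(C)(C)C | intermediate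
31 | (1R,2S,5R,8S)-2-methyl-5-{(2R)-1-[(tert-butyldimethylsilyl)oxy]propan-2-yl}-8-{3-[(tert-butyldiphenylsilyl)oxy]propyl}-1-[(3E)-4-iodopent-3-en-1-yl]-6-oxabicyclo[3.2.1]octane-2,7-diol (C7 epimers) | I/C(C)=C/CC[C@]12C(O)O[C@]([C@H](C)CO[Si](C)(C)C(C)(C)C)(CC[C@]1(C)O)[C@H]2CCCO[Si](c3ccccc3)(c3ccccc3)C(C)(C)C | intermediate
32 | (1S,2S,5R,8S)-2-methyl-5-{(2R)-1-[(tert-butyldimethylsilyl)oxy]propan-2-yl}-8-{3-[(tert-butyldiphenylsilyl)oxy]propyl}-1-[(3E)-4-iodopent-3-en-1-yl]-6-oxabicyclo[3.2.1]octan-2-ol | I/C(C)=C/CC[C@]12CO[C@]([C@H](C)CO[Si](C)(C)C(C)(C)C)(CC[C@]1(C)O)[C@H]2CCCO[Si](c3ccccc3)(c3ccccc3)C(C)(C)C | intermediate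
33 | chlorobis(cyclopentadienyl){(E)-2-[(1R,5S)-2,5,6,6-tetramethylcyclohex-2-en-1-yl]ethenyl}zirconium | CC1=CC[C@H](C)C(C)(C)[C@@H]1/C=C/[Zr](Cl)(C1C=CC=C1)C1C=CC=C1 | intermediate
34 | (1S,2S,5R,8S)-2-methyl-1-{(3E,5E)-4-methyl-6-[(1R,5S)-2,5,6,6-tetramethylcyclohex-2-en-1-yl]hexa-3,5-dien-1-yl}-5-{(2R)-1-[(tert-butyldimethylsilyl)oxy]propan-2-yl}-8-{3-[(tert-butyldiphenylsilyl)oxy]propyl}-6-oxabicyclo[3.2.1]octan-2-ol | CC1=CC[C@H](C)C(C)(C)[C@@H]1/C=C/C(C)=C/CC[C@]12CO[C@]([C@H](C)CO[Si](C)(C)C(C)(C)C)(CC[C@]1(C)O)[C@H]2CCCO[Si](c3ccccc3)(c3ccccc3)C(C)(C)C | intermediate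
35 | (2R)-2-[(1S,2S,5R,8S)-2-hydroxy-2-methyl-1-{(3E,5E)-4-methyl-6-[(1R,5S)-2,5,6,6-tetramethylcyclohex-2-en-1-yl]hexa-3,5-dien-1-yl}-8-{3-[(tert-butyldiphenylsilyl)oxy]propyl}-6-oxabicyclo[3.2.1]octan-5-yl]propan-1-ol | CC1=CC[C@H](C)C(C)(C)[C@@H]1/C=C/C(C)=C/CC[C@]12CO[C@]([C@H](C)CO)(CC[C@]1(C)O)[C@H]2CCCO[Si](c3ccccc3)(c3ccccc3)C(C)(C)C | intermediate
36 | (2S)-2-[(1S,2S,5R,8S)-2-hydroxy-2-methyl-1-{(3E,5E)-4-methyl-6-[(1R,5S)-2,5,6,6-tetramethylcyclohex-2-en-1-yl]hexa-3,5-dien-1-yl}-8-{3-[(tert-butyldiphenylsilyl)oxy]propyl}-6-oxabicyclo[3.2.1]octan-5-yl]propanal | CC1=CC[C@H](C)C(C)(C)[C@@H]1/C=C/C(C)=C/CC[C@]12CO[C@]([C@H](C)C=O)(CC[C@]1(C)O)[C@H]2CCCO[Si](c3ccccc3)(c3ccccc3)C(C)(C)C | intermediate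
37 | (2S)-2-[(1S,2S,5R,8S)-2-hydroxy-8-(3-hydroxypropyl)-2-methyl-1-{(3E,5E)-4-methyl-6-[(1R,5S)-2,5,6,6-tetramethylcyclohex-2-en-1-yl]hexa-3,5-dien-1-yl}-6-oxabicyclo[3.2.1]octan-5-yl]propanal | CC1=CC[C@H](C)C(C)(C)[C@@H]1/C=C/C(C)=C/CC[C@]12CO[C@]([C@H](C)C=O)(CC[C@]1(C)O)[C@H]2CCCO | target

## Step count and risk

Total step count: 21. Longest linear sequence: 13 steps (16 → 37, steps 9–21).

Steps most likely to fail:

Step 15 (Mn(III) cyclisation/lactonisation). The risks are a modest facial ratio from a single allylic centre, elimination of the tertiary radical or cation to alkenes instead of lactone, and partial TBS loss in AcOH. The fallback sets out from 27 and comes back at 29. Bromination of 27 (NaH, then NBS, THF, 0 °C) gives the α-bromo keto ester F1. Bromine-atom-transfer radical cyclisation (CuBr/TPMA, or fac-Ir(ppy)3 with blue light) closes the same 6-endo ring and leaves the tertiary bromide F2. AgOTf with 2,6-di-tert-butylpyridine in CH2Cl2 at −40 °C then ionises F2, and the tert-butyl ester lactonises to 29. The C–C bond is still formed by a radical, but cyclisation and cation capture are separated and no oxidant or acetic acid is present.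

Step 6 (γ-selective alkynylation next to a quaternary carbon). The risk is α-substitution or no reaction at the hindered γ-carbon. The fallback sets out from 7 and comes back at 11. Alkylation of 7 (KH, Bu3SnCH2I) gives the stannylmethyl ether F3. n-BuLi at −78 °C triggers tin–lithium exchange and a Still–Wittig [2,3] shift that delivers CH2OH suprafacially, cis to the 5-methyl, as the homoallylic alcohol F4. Dess–Martin oxidation gives the β,γ-unsaturated aldehyde F5, and lithiated trimethylsilyldiazomethane (Colvin, −78 °C) converts it into 11. This intramolecular delivery does not depend on a copper reagent reaching the hindered carbon.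

Step 17 (one-pot lactone to ether beside a tertiary alcohol). The risk is ionisation or ionic reduction of the tertiary alcohol, or over-reduction of the lactol. The fallback sets out from 30 and comes back at 32. LiBH4 (THF, MeOH) opens the lactone to the triol F6. TsCl in pyridine sulfonylates the only primary hydroxyl to the tosylate F7. KOt-Bu in THF then closes the oxolane by 5-exo-tet Williamson attack of the tertiary alkoxide on the ether carbon (the competing oxetane closure from the other tertiary alkoxide is slower), giving 32 without any Lewis acid.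

## Further compounds

F1 | step 15 | tert-butyl (6Z)-2-bromo-6-{(2S)-1-[(tert-butyldimethylsilyl)oxy]propan-2-yl}-10-[(tert-butyldiphenylsilyl)oxy]-2-[(3E)-4-iodopent-3-en-1-yl]-3-oxodec-6-enoate | CC(C)(C)OC(=O)C(Br)(CC/C=C(C)/I)C(=O)CC/C(=C/CCCO[Si](c1ccccc1)(c1ccccc1)C(C)(C)C)[C@H](C)CO[Si](C)(C)C(C)(C)C
F2 | step 15 | tert-butyl 3-bromo-3-{(2R)-1-[(tert-butyldimethylsilyl)oxy]propan-2-yl}-2-{3-[(tert-butyldiphenylsilyl)oxy]propyl}-1-[(3E)-4-iodopent-3-en-1-yl]-6-oxocyclohexane-1-carboxylate (C1 and C2 as in 29, C3 epimers) | I/C(C)=C/CC[C@]1(C(=O)OC(C)(C)C)C(=O)CCC(Br)([C@H](C)CO[Si](C)(C)C(C)(C)C)[C@H]1CCCO[Si](c2ccccc2)(c2ccccc2)C(C)(C)C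
F3 | step 6 | tributyl({[(1R,5S)-2,4,4,5-tetramethylcyclohex-2-en-1-yl]oxy}methyl)stannane | CC1=CC(C)(C)[C@@H](C)C[C@H]1OC[Sn](CCCC)(CCCC)CCCC
F4 | step 6 | [(1R,5S)-2,5,6,6-tetramethylcyclohex-2-en-1-yl]methanol | CC1=CC[C@H](C)C(C)(C)[C@@H]1CO
F5 | step 6 | (1R,5S)-2,5,6,6-tetramethylcyclohex-2-ene-1-carbaldehyde | CC1=CC[C@H](C)C(C)(C)[C@@H]1C=O
F6 | step 17 | 2-(hydroxymethyl)-2-[(3E)-4-iodopent-3-en-1-yl]-1-methyl-4-{(2R)-1-[(tert-butyldimethylsilyl)oxy]propan-2-yl}-3-{3-[(tert-butyldiphenylsilyl)oxy]propyl}cyclohexane-1,4-diol (ring centres as in 30) | I/C(C)=C/CC[C@]1(CO)[C@@](C)(O)CC[C@](O)([C@H](C)CO[Si](C)(C)C(C)(C)C)[C@H]1CCCO[Si](c2ccccc2)(c2ccccc2)C(C)(C)C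
F7 | step 17 | primary 4-methylbenzenesulfonate of F6 | I/C(C)=C/CC[C@]1(COS(=O)(=O)c2ccc(C)cc2)[C@@](C)(O)CC[C@](O)([C@H](C)CO[Si](C)(C)C(C)(C)C)[C@H]1CCCO[Si](c3ccccc3)(c3ccccc3)C(C)(C)C
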